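**Retrosynthetic overview**
1. Feature: in each benzopyran unit, O1 (on C8a) lies para to C6, the carbon bonded to the bridge CH. While C8 is unsubstituted, the two carbons ortho to that oxygen (later C4a and C8) are equivalent across the C6–C8a axis. A 1,1-dimethylpropargyl ether on this oxygen can therefore close onto the ring in only one way.
2. Endgame disconnections: both C8–acyl bonds are cut first (twofold Friedel–Crafts acylation at the single free ring carbon). Next come both C3–C4 saturations together with the four 5-O/7-O benzyl groups (one hydrogenation).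
3. Key disconnection: both C4–C4a bonds, made by twofold gold-catalysed 6-endo hydroarylation of a bridged bis(aryl 1,1-dimethylpropargyl ether). The two pyran rings are the only rings built, and they form one after the other in the same flask.
4. The four hydroxyls beside the bridge are carried as benzyl ethers. Six free phenols cannot be etherified site-selectively with confidence, since those beside the bridge are acidified by inter-ring hydrogen bonding. Free phloroglucinol also tends to oligomerise and to form xanthenes with aldehydes.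
5. The bridge is therefore set regiospecifically. 3,5-Bis(benzyloxy)phenol receives TIPS on its lone OH, is lithiated between the two benzyloxy groups and adds twice to methyl 6-methylheptanoate. Ionic reduction follows, and TIPS is then exchanged for the propargyl groups.

Key step: step 6

Remark: the bridge carbon bears two identical aryl groups, so the target is achiral and needs no stereocontrol. Slow rotation about the aryl–CH bonds is assumed to give no separable isomers.

**Step 1**
Reactants: 1 3,5-bis(benzyloxy)phenol; 2 chlorotriisopropylsilane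
Product: 3 [3,5-bis(benzyloxy)phenoxy]triisopropylsilane
Conditions: 2 (1.2 equiv), imidazole (2.5 equiv), DMF, rt
Reagents that add atoms: chlorotriisopropylsilane 2, CC(C)[Si](Cl)(C(C)C)C(C)C
Why: Imidazole-promoted O-silylation of the only free phenol is routine, and the bulky TIPS ether masks the oxygen that becomes O1 while neither directing nor allowing lithiation at its two neighbouring carbons in step 2.

**Step 2**
Reactants: 3 [3,5-bis(benzyloxy)phenoxy]triisopropylsilane; 4 methyl 6-methylheptanoate
Product: 7 1,1-bis[2,6-bis(benzyloxy)-4-(triisopropylsilyloxy)phenyl]-6-methylheptan-1-ol, via aryllithium 5 (not isolated), via aryl ketone 6 (not isolated)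
Conditions: 3 (2.3 equiv), n-BuLi (2.3 equiv), TMEDA (2.3 equiv), Et2O, 0 °C; then 4 (1.0 equiv), −78 °C to rt; H2O quench
Reagents that add atoms: methyl 6-methylheptanoate 4, CC(C)CCCCC(=O)OC
Why: Directed ortho-metalation removes the proton flanked by the two benzyloxy groups (cooperative lithium coordination, TIPS-shielded alternatives, benzylic deprotonation being slow with n-BuLi in Et2O at 0 °C), and aryllithium 5 then adds twice to the ester by addition–elimination to ketone 6 and 1,2-addition, so both aryl–carbon bonds are set para to the silyloxy group without a regiochemical choice.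

**Step 3**
Reactants: 7 1,1-bis[2,6-bis(benzyloxy)-4-(triisopropylsilyloxy)phenyl]-6-methylheptan-1-ol
Product: 9 1,1-bis[2,6-bis(benzyloxy)-4-(triisopropylsilyloxy)phenyl]-6-methylheptane, via diarylalkyl cation 8 (not isolated)
Conditions: Et3SiH (5 equiv), CF3CO2H (10 equiv), CH2Cl2, −20 to 0 °C
Reagents that add atoms: none
Why: Ionic hydrogenation: CF3CO2H ionises the tertiary, doubly benzylic alcohol to the strongly stabilised cation 8, Et3SiH transfers hydride to it (any 1,1-diarylalkene formed by proton loss is reprotonated to 8), aryl benzyl and aryl TIPS ethers tolerate the short cold acid exposure, and the new CH carries two identical aryl groups and is no stereocentre.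

**Step 4**
Reactants: 9 1,1-bis[2,6-bis(benzyloxy)-4-(triisopropylsilyloxy)phenyl]-6-methylheptane
Product: 10 4,4'-(6-methylheptane-1,1-diyl)bis[3,5-bis(benzyloxy)phenol]
Conditions: TBAF (2.4 equiv), AcOH (2.4 equiv), THF, 0 °C
Reagents that add atoms: none
Why: Fluoride-induced cleavage of the two aryl silyl ethers is driven by the Si–F bond, leaves the benzyl ethers untouched, and the AcOH buffer keeps the electron-rich phenols protonated and so less prone to air oxidation.

**Step 5**
Reactants: 10 4,4'-(6-methylheptane-1,1-diyl)bis[3,5-bis(benzyloxy)phenol]; 11 3-chloro-3-methylbut-1-yne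
Product: 12 1,1-bis[2,6-bis(benzyloxy)-4-(2-methylbut-3-yn-2-yloxy)phenyl]-6-methylheptane (tetra-O-benzyl form of the bridged bis(phloroglucinol) bis(1,1-dimethylpropargyl) ether)
Conditions: 11 (3 equiv), CuCl2·2H2O (2 mol %), DBU (3 equiv), MeCN–CH2Cl2, 0 °C, N2
Reagents that add atoms: 3-chloro-3-methylbut-1-yne 11, CC(C)(Cl)C#C
Why: Copper-catalysed propargylic etherification: the copper acetylide of 11 loses chloride to give an allenylidene-type electrophile that the DBU-generated phenoxide captures at the tertiary carbon, and since 10 has only the two unhindered hydroxyls para to the bridge no site selectivity is asked for.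

**Step 6**
Reactants: 12 1,1-bis[2,6-bis(benzyloxy)-4-(2-methylbut-3-yn-2-yloxy)phenyl]-6-methylheptane
Product: 14 1,1-bis[5,7-bis(benzyloxy)-2,2-dimethyl-2H-chromen-6-yl]-6-methylheptane, via monochromene 13 (not isolated)
Conditions: Ph3PAuNTf2 (5 mol %), dry CH2Cl2 (0.05 M), 4 Å molecular sieves, rt
Reagents that add atoms: none
Why: The cationic monovalent gold fragment Ph3PAu+ binds a terminal alkyne of 12, the ring carbon ortho to the ether oxygen attacks the terminal alkyne carbon opposite to gold, and loss of the ring proton followed by protodeauration of the vinylgold species releases the 2H-chromene and the catalyst, after which the same sequence on monochromene 13 gives 14. The closest known reaction type is the gold-catalysed intramolecular hydroarylation of aryl propargyl ethers to 2H-chromenes, for which Ph3PAuNTf2 at room temperature is an established catalyst, also with 1,1-dimethylpropargyl ethers of alkoxy-substituted phenols. Each of the two pyran rings closes in the 6-endo-dig mode and forms its C4–C4a bond; the 5-exo mode is disfavoured with an electron-rich arene, and the gem-dimethyl group at C2 folds the chain toward the ring (Thorpe–Ingold effect). No stereocentre is present in 14, because the bridge carbon is stereogenic only in racemic 13 and loses this character when the second ring closes. The step needs regioselectivity and chemoselectivity: the first comes from the substrate, since on each ring the two carbons ortho to the propargyl ether are equivalent (same benzyloxy neighbour, C8 still free), and the second from the benzyl ethers, which leave no O–H group that could add to the activated alkyne or bind gold. Dry solvent and sieves hold back alkyne hydration, and the mild temperature keeps the tertiary propargylic C–O bond from ionising.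

**Step 7**
Reactants: 14 1,1-bis[5,7-bis(benzyloxy)-2,2-dimethyl-2H-chromen-6-yl]-6-methylheptane
Product: 15 1,1-bis(5,7-dihydroxy-2,2-dimethylchroman-6-yl)-6-methylheptane
Conditions: H2 (1 atm), 10% Pd/C, EtOAc–MeOH, rt
Reagents that add atoms: none
Why: Heterogeneous catalytic hydrogenation saturates both styrene-type C3=C4 bonds and hydrogenolyses the four aryl benzyl ethers in one operation, while the chroman C–O bonds and the diarylmethine C–C bonds are inert under these conditions.

**Step 8**
Reactants: 15 1,1-bis(5,7-dihydroxy-2,2-dimethylchroman-6-yl)-6-methylheptane; 16 isobutyryl chloride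
Product: 17 1,1-bis(5,7-dihydroxy-8-isobutyryl-2,2-dimethylchroman-6-yl)-6-methylheptane (CNP0275635.0)
Conditions: 16 (2.6 equiv), TiCl4 (5 equiv), CH2Cl2, 0 °C to rt; cold 1 M HCl work-up
Reagents that add atoms: isobutyryl chloride 16, CC(C)C(Cl)=O
Why: Friedel–Crafts acylation promoted by TiCl4, a promoter that is compatible with alkylidene-bridged phloroglucinols: the titanium phenoxide at 7-O guides the acyl chloride to the adjacent C8, the one unsubstituted carbon of each ring, the chelated ortho-hydroxy ketone deactivates its ring against further attack, and aryl esters formed at oxygen are funnelled to the C-acyl product by Fries rearrangement.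

**Compound list**
1 | 3,5-bis(benzyloxy)phenol | Oc1cc(OCc2ccccc2)cc(OCc2ccccc2)c1 | starting material
2 | chlorotriisopropylsilane | CC(C)[Si](Cl)(C(C)C)C(C)C | starting material
3 | [3,5-bis(benzyloxy)phenoxy]triisopropylsilane | CC(C)[Si](Oc1cc(OCc2ccccc2)cc(OCc2ccccc2)c1)(C(C)C)C(C)C | intermediate
4 | methyl 6-methylheptanoate | CC(C)CCCCC(=O)OC | starting material
5 | [2,6-bis(benzyloxy)-4-(triisopropylsilyloxy)phenyl]lithium (not isolated) | [Li]c1c(OCc2ccccc2)cc(O[Si](C(C)C)(C(C)C)C(C)C)cc1OCc1ccccc1 | intermediate
6 | 1-[2,6-bis(benzyloxy)-4-(triisopropylsilyloxy)phenyl]-6-methylheptan-1-one (not isolated) | CC(C)CCCCC(=O)c1c(OCc2ccccc2)cc(O[Si](C(C)C)(C(C)C)C(C)C)cc1OCc1ccccc1 | intermediate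
7 | 1,1-bis[2,6-bis(benzyloxy)-4-(triisopropylsilyloxy)phenyl]-6-methylheptan-1-ol | CC(C)CCCCC(O)(c1c(OCc2ccccc2)cc(O[Si](C(C)C)(C(C)C)C(C)C)cc1OCc1ccccc1)c1c(OCc2ccccc2)cc(O[Si](C(C)C)(C(C)C)C(C)C)cc1OCc1ccccc1 | intermediate
8 | 1,1-bis[2,6-bis(benzyloxy)-4-(triisopropylsilyloxy)phenyl]-6-methylheptan-1-ylium (not isolated) | CC(C)CCCC[C+](c1c(OCc2ccccc2)cc(O[Si](C(C)C)(C(C)C)C(C)C)cc1OCc1ccccc1)c1c(OCc2ccccc2)cc(O[Si](C(C)C)(C(C)C)C(C)C)cc1OCc1ccccc1 | intermediate
9 | 1,1-bis[2,6-bis(benzyloxy)-4-(triisopropylsilyloxy)phenyl]-6-methylheptane | CC(C)CCCCC(c1c(OCc2ccccc2)cc(O[Si](C(C)C)(C(C)C)C(C)C)cc1OCc1ccccc1)c1c(OCc2ccccc2)cc(O[Si](C(C)C)(C(C)C)C(C)C)cc1OCc1ccccc1 | intermediate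
10 | 4,4'-(6-methylheptane-1,1-diyl)bis[3,5-bis(benzyloxy)phenol] | CC(C)CCCCC(c1c(OCc2ccccc2)cc(O)cc1OCc1ccccc1)c1c(OCc2ccccc2)cc(O)cc1OCc1ccccc1 | intermediate
11 | 3-chloro-3-methylbut-1-yne | CC(C)(Cl)C#C | starting material
12 | 1,1-bis[2,6-bis(benzyloxy)-4-(2-methylbut-3-yn-2-yloxy)phenyl]-6-methylheptane (key-step precursor, O-benzyl protected) | CC(C)CCCCC(c1c(OCc2ccccc2)cc(OC(C)(C)C#C)cc1OCc1ccccc1)c1c(OCc2ccccc2)cc(OC(C)(C)C#C)cc1OCc1ccccc1 | intermediate
13 | 1-[2,6-bis(benzyloxy)-4-(2-methylbut-3-yn-2-yloxy)phenyl]-1-[5,7-bis(benzyloxy)-2,2-dimethyl-2H-chromen-6-yl]-6-methylheptane (racemic, not isolated) | CC(C)CCCCC(c1c(OCc2ccccc2)cc(OC(C)(C)C#C)cc1OCc1ccccc1)c1c(OCc2ccccc2)cc2OC(C)(C)C=Cc2c1OCc1ccccc1 | intermediate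
14 | 1,1-bis[5,7-bis(benzyloxy)-2,2-dimethyl-2H-chromen-6-yl]-6-methylheptane (key-step product, O-benzyl protected) | CC(C)CCCCC(c1c(OCc2ccccc2)cc2OC(C)(C)C=Cc2c1OCc1ccccc1)c1c(OCc2ccccc2)cc2OC(C)(C)C=Cc2c1OCc1ccccc1 | intermediate
15 | 1,1-bis(5,7-dihydroxy-2,2-dimethylchroman-6-yl)-6-methylheptane | CC(C)CCCCC(c1c(O)cc2OC(C)(C)CCc2c1O)c1c(O)cc2OC(C)(C)CCc2c1O | intermediate
16 | isobutyryl chloride | CC(C)C(Cl)=O | starting material
17 | 1,1-bis(5,7-dihydroxy-8-isobutyryl-2,2-dimethylchroman-6-yl)-6-methylheptane (CNP0275635.0) | CC(C)CCCCC(c1c(O)c2c(c(C(=O)C(C)C)c1O)OC(C)(C)CC2)c1c(O)c2c(c(C(=O)C(C)C)c1O)OC(C)(C)CC2 | target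

**Total step count:** 8
**Longest linear sequence:** 8 steps (fully linear; 2, 4, 11 and 16 are bought)

**Steps most likely to fail**

*Step 6.* Several processes could defeat the closure. The gold catalyst or traces of HNTf2 may ionise the tertiary propargylic C–O bond. Adventitious water may hydrate the alkyne. The reaction may stall after the first ring closure, or the electron-rich chromene may oligomerise under acid.

The fallback sets out from bisphenol 10 and omits the propargyl ether. Compound 10 is heated with 3-methylbut-2-enal, PhB(OH)2 and AcOH in toluene with azeotropic removal of water. This brings about ortho-hydroxyalkylation, loss of water and oxa-6π electrocyclisation on both rings. The two carbons ortho to each free OH are again equivalent, and the sequence rejoins the route at 14.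

*Step 2.* Proton transfer from the α-CH2 of the intermediate ketone to the hindered aryllithium may outrun the second addition. Aryl transfer would then stop after one ring.

The fallback sets out from 3 and places the alkyl group last, on a carbonyl that has no α-hydrogen. Aryllithium 5 (two equivalents) is added to ethyl formate to give bis[2,6-bis(benzyloxy)-4-(triisopropylsilyloxy)phenyl]methanol F1. Oxidation with MnO2 in CH2Cl2 gives bis[2,6-bis(benzyloxy)-4-(triisopropylsilyloxy)phenyl]methanone F2. Addition of 5-methylhexyllithium F3 (from 1-bromo-5-methylhexane and lithium metal in Et2O) at −78 to 0 °C then rejoins the route at 7.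

*Step 8.* The Lewis acid and the HCl released may trigger retro-Friedel–Crafts cleavage of the bridge at a ring that is not yet acylated. They may also open the chroman ether so that it re-closes onto the 5-oxygen. Acylation might also stop at oxygen.

The fallback sets out from 14 and avoids acid on the free polyphenol:
- Diimide reduction (2-nitrobenzenesulfonylhydrazide, Et3N) saturates the alkenes with the benzyl ethers kept, giving 1,1-bis[5,7-bis(benzyloxy)-2,2-dimethylchroman-6-yl]-6-methylheptane F4.
- NBS in CH2Cl2 at 0 °C brominates the only free ring position, giving 1,1-bis[5,7-bis(benzyloxy)-8-bromo-2,2-dimethylchroman-6-yl]-6-methylheptane F5.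
- Bromine–lithium exchange with n-BuLi in THF at −78 °C gives the 8,8'-dilithio compound F6.
- Trapping F6 with N-methoxy-N-methylisobutyramide gives 1,1-bis[5,7-bis(benzyloxy)-8-isobutyryl-2,2-dimethylchroman-6-yl]-6-methylheptane F7.
- Hydrogenolysis over Pd/C in EtOAc rejoins the route at 17.

**Further compounds**
F0 | step 6 | none | none
F1 | step 2 | bis[2,6-bis(benzyloxy)-4-(triisopropylsilyloxy)phenyl]methanol | OC(c1c(OCc2ccccc2)cc(O[Si](C(C)C)(C(C)C)C(C)C)cc1OCc1ccccc1)c1c(OCc2ccccc2)cc(O[Si](C(C)C)(C(C)C)C(C)C)cc1OCc1ccccc1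
F2 | step 2 | bis[2,6-bis(benzyloxy)-4-(triisopropylsilyloxy)phenyl]methanone | O=C(c1c(OCc2ccccc2)cc(O[Si](C(C)C)(C(C)C)C(C)C)cc1OCc1ccccc1)c1c(OCc2ccccc2)cc(O[Si](C(C)C)(C(C)C)C(C)C)cc1OCc1ccccc1
F3 | step 2 | 5-methylhexyllithium | [Li]CCCCC(C)C
F4 | step 8 | 1,1-bis[5,7-bis(benzyloxy)-2,2-dimethylchroman-6-yl]-6-methylheptane | CC(C)CCCCC(c1c(OCc2ccccc2)cc2OC(C)(C)CCc2c1OCc1ccccc1)c1c(OCc2ccccc2)cc2OC(C)(C)CCc2c1OCc1ccccc1
F5 | step 8 | 1,1-bis[5,7-bis(benzyloxy)-8-bromo-2,2-dimethylchroman-6-yl]-6-methylheptane | CC(C)CCCCC(c1c(OCc2ccccc2)c(Br)c2OC(C)(C)CCc2c1OCc1ccccc1)c1c(OCc2ccccc2)c(Br)c2OC(C)(C)CCc2c1OCc1ccccc1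
F6 | step 8 | 1,1-bis[5,7-bis(benzyloxy)-8-lithio-2,2-dimethylchroman-6-yl]-6-methylheptane | CC(C)CCCCC(c1c(OCc2ccccc2)c([Li])c2OC(C)(C)CCc2c1OCc1ccccc1)c1c(OCc2ccccc2)c([Li])c2OC(C)(C)CCc2c1OCc1ccccc1
F7 | step 8 | 1,1-bis[5,7-bis(benzyloxy)-8-isobutyryl-2,2-dimethylchroman-6-yl]-6-methylheptane | CC(C)CCCCC(c1c(OCc2ccccc2)c(C(=O)C(C)C)c2OC(C)(C)CCc2c1OCc1ccccc1)c1c(OCc2ccccc2)c(C(=O)C(C)C)c2OC(C)(C)CCc2c1OCc1ccccc1
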